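**Retrosynthetic overview**

1. Target 13 ⇐ 12 by desilylation ⇐ 11 by Baeyer–Villiger oxidation: an acetyl group on the quaternary ring-fusion carbon is the latent acetoxy group.
2. 11 ⇐ 8 + 2: ring B (the oxolane whose ArCH carbon is bonded to the quaternary carbon) is cut at its CH2–O bond and at its ArCH–C(quaternary) bond, a formal [3+2] annulation of the aldehyde C=O of 2 onto the cyclopropane of 8, run as an iodide relay (ring opening, aldol, etherification).
3. Enabling feature: the quaternary ring-fusion carbon bears an oxygen and is linked through the ring-fusion CH to the CH2–O carbon of ring B. With acetyl in place of acetoxy these three carbons can be a ketone-activated cyclopropane fused to ring A, with the acetyl-bearing carbon as latent enolate and the CH2 as latent electrophile.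
4. 8 ⇐ 6 by gold-catalysed alkyne oxidation/cyclopropanation, which closes ring A and the cyclopropane together; 6 ⇐ (S)-allylic alcohol 4 + 1-bromobut-2-yne 5; 4 ⇐ vanillin 1 via aldehyde 2, which is also the partner in the key step.
5. Ring order: ring A (oxolane with the aryl group remote from the quaternary carbon) plus cyclopropane in step 5, then ring B in step 6.

Key step: step 6

Remark: in names, Ar = 3-methoxy-4-[(triisopropylsilyl)oxy]phenyl; all SMILES are written in full; the target is taken as the (1S,2R,5R,6S) enantiomer encoded by the given SMILES.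

**Step 1**
Reactants: 1 vanillin
Product: 2 3-methoxy-4-[(triisopropylsilyl)oxy]benzaldehyde (ArCHO)
Conditions: i-Pr3SiCl, imidazole, DMF, rt
Reagents that add atoms: triisopropylsilyl chloride, CC(C)[Si](Cl)(C(C)C)C(C)C
Why: Imidazole-promoted O-silylation of the phenol gives a bulky aryl silyl ether that should survive the organometallic, basic, Lewis-acidic and peracid steps and be removable by fluoride without touching a tertiary acetate.

**Step 2**
Reactants: 2 ArCHO
Product: 3 rac-1-Ar-prop-2-en-1-ol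
Conditions: CH2=CHMgBr, THF, −78 to 0 °C; aq. NH4Cl
Reagents that add atoms: vinylmagnesium bromide, C=C[Mg]Br
Why: Grignard 1,2-addition of a vinyl nucleophile to the aldehyde gives the allylic benzylic alcohol as a racemate, with no stereocontrol sought at this stage.

**Step 3**
Reactants: 3 rac-1-Ar-prop-2-en-1-ol
Product: 4 (S)-1-Ar-prop-2-en-1-ol (recovered unreacted enantiomer)
Conditions: Candida antarctica lipase B (immobilised), vinyl acetate, t-BuOMe, 30 °C, run to just past half conversion
Reagents that add atoms: none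
Why: Lipase-catalysed kinetic resolution by enantioselective transesterification should acetylate the (R)-alcohol (aryl as the large group) and leave the (S)-alcohol, which carries the benzylic stereocentre of ring A.

**Step 4**
Reactants: 4 (S)-1-Ar-prop-2-en-1-ol; 5 1-bromobut-2-yne
Product: 6 (S)-3-(but-2-yn-1-yloxy)-3-Ar-prop-1-ene
Conditions: NaH, n-Bu4NI (cat.), THF, 0 °C to rt
Reagents that add atoms: none
Why: Williamson etherification of the sodium alkoxide with a reactive propargylic bromide leaves the benzylic stereocentre untouched.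

**Step 5**
Reactants: 6 (S)-3-(but-2-yn-1-yloxy)-3-Ar-prop-1-ene
Product: 8 1-[(1S,4S,5S)-4-Ar-3-oxabicyclo[3.1.0]hexan-1-yl]ethan-1-one, via α-oxo gold carbene 7 (not isolated)
Conditions: Ph3PAuNTf2 (5 mol %), 8-methylquinoline N-oxide (1.5 equiv), ClCH2CH2Cl, rt
Reagents that add atoms: 8-methylquinoline N-oxide, Cc1cccc2ccc[n+]([O-])c12
Why: In this gold-catalysed alkyne oxidation/intramolecular cyclopropanation of a 1,6-enyne, the propargylic oxygen polarises the alkyne so that the N-oxide should deliver oxygen to the methyl-bearing carbon, and carbene 7 should then cyclopropanate the vinyl group from the face that lets the aryl group point away from the forming bicycle (exo, trans to the cyclopropane CH2), which sets both ring-fusion centres relative to the benzylic one.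

**Step 6**
Reactants: 8 1-[(1S,4S,5S)-4-Ar-3-oxabicyclo[3.1.0]hexan-1-yl]ethan-1-one; 2 ArCHO
Product: 11 1-[(1S,2R,5R,6S)-2,6-bis(Ar)-3,7-dioxabicyclo[3.3.0]octan-1-yl]ethan-1-one, via iodomagnesium enolate 9 (not isolated), via iodomagnesium aldolate 10 (not isolated)
Conditions: MgI2 (1.2 equiv), 2 (1.5 equiv), THF, 65 °C, sealed tube
Reagents that add atoms: none
Why: Proposed new method: MgI2 should bind the acetyl oxygen and the ring-A oxygen of 8 as a six-membered chelate, iodide should open the ketone-activated cyclopropane by SN2 attack at its unsubstituted CH2 carbon (homo-conjugate addition), and the tetrasubstituted (Z)-enolate 9 should add to aldehyde 2 to give aldolate 10, whose alkoxide displaces the primary iodide and returns MgI2. The closest known reaction types are the MgI2-mediated ring expansion of donor-free acyl cyclopropanes with aldimines to pyrrolidines and the iodide-induced ring-opening aldol reaction of cyclopropyl ketones with aldehydes; here the aldolate oxygen, not a nitrogen, closes the ring in the same flask. Ring B closes by 5-exo-tet Williamson substitution at the CH2I carbon after the intermolecular aldol C–C bond formation. The quaternary centre is controlled by the ring fusion, because the aldol step is reversible and only the aldolate whose carbinol carbon lies cis to the CH2I group can close to the cis-fused bicycle, so the other facial isomer should be funnelled back through 9. The benzylic carbinol centre is controlled by a closed chair-like six-membered transition state of the chelated (Z)-enolate with the aldehyde aryl group equatorial, which places the new aryl group exo and cis to the acetyl group. The step needs iodide attack at CH2 and not at the ring-fusion CH, and C- over O-alkylation of the enolate; the primary carbon is the only unhindered SN2 site, and the chelate to the ring-A oxygen holds the enolate oxygen away from the CH2I group, so a Cloke–Wilson-type closure is geometrically blocked.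

**Step 7**
Reactants: 11 1-[(1S,2R,5R,6S)-2,6-bis(Ar)-3,7-dioxabicyclo[3.3.0]octan-1-yl]ethan-1-one
Product: 12 (1S,2R,5R,6S)-2,6-bis(Ar)-3,7-dioxabicyclo[3.3.0]octan-1-yl acetate
Conditions: mCPBA, NaHCO3, CH2Cl2, 0 °C to rt
Reagents that add atoms: 3-chloroperbenzoic acid (mCPBA), OOC(=O)c1cccc(Cl)c1
Why: In this Baeyer–Villiger oxidation the fully substituted ring-fusion carbon should migrate in preference to methyl and with retention of configuration, turning the acetyl group directly into the tertiary acetate.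

**Step 8**
Reactants: 12 (1S,2R,5R,6S)-2,6-bis(Ar)-3,7-dioxabicyclo[3.3.0]octan-1-yl acetate
Product: 13 1-acetoxypinoresinol, (1S,2R,5R,6S)-2,6-bis(4-hydroxy-3-methoxyphenyl)-3,7-dioxabicyclo[3.3.0]octan-1-yl acetate
Conditions: Bu4NF (2.2 equiv), AcOH (2.5 equiv), THF, 0 °C
Reagents that add atoms: none
Why: Fluoride-mediated cleavage of the two aryl silyl ethers, buffered with acetic acid so that phenoxide does not cleave or transfer the hindered tertiary acetate, should release the target without touching any stereocentre.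

**Compound list**

1 | vanillin (4-hydroxy-3-methoxybenzaldehyde) | COc1cc(C=O)ccc1O | starting material
2 | 3-methoxy-4-[(triisopropylsilyl)oxy]benzaldehyde (ArCHO) | COc1cc(C=O)ccc1O[Si](C(C)C)(C(C)C)C(C)C | intermediate
3 | rac-1-Ar-prop-2-en-1-ol | C=CC(O)c1ccc(O[Si](C(C)C)(C(C)C)C(C)C)c(OC)c1 | intermediate
4 | (S)-1-Ar-prop-2-en-1-ol | C=C[C@H](O)c1ccc(O[Si](C(C)C)(C(C)C)C(C)C)c(OC)c1 | intermediate
5 | 1-bromobut-2-yne | CC#CCBr | starting material
6 | (S)-3-(but-2-yn-1-yloxy)-3-Ar-prop-1-ene | C=C[C@H](OCC#CC)c1ccc(O[Si](C(C)C)(C(C)C)C(C)C)c(OC)c1 | intermediate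
7 | α-oxo gold carbene: (triphenylphosphine)gold carbene at the ether-bearing alkyne carbon of 6, acetyl on the carbene carbon, (S) at the benzylic carbon, triflimide counter-ion (formed in the flask, not isolated) | C=C[C@H](OCC(=[Au][P+](c1ccccc1)(c1ccccc1)c1ccccc1)C(C)=O)c1ccc(O[Si](C(C)C)(C(C)C)C(C)C)c(OC)c1.FC(F)(F)S(=O)(=O)[N-]S(=O)(=O)C(F)(F)F | intermediate
8 | 1-[(1S,4S,5S)-4-Ar-3-oxabicyclo[3.1.0]hexan-1-yl]ethan-1-one (aryl trans to the cyclopropane CH2) | CC(=O)[C@]12CO[C@H](c3ccc(O[Si](C(C)C)(C(C)C)C(C)C)c(OC)c3)[C@H]1C2 | intermediate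
9 | iodomagnesium (Z)-1-[(4S,5S)-4-(iodomethyl)-5-Ar-oxolan-3-ylidene]ethan-1-olate (enolate oxygen cis to the ring CH2O; CH2I and Ar trans; formed in the flask, not isolated) | C/C(O[Mg]I)=C1/CO[C@H](c2ccc(O[Si](C(C)C)(C(C)C)C(C)C)c(OC)c2)[C@H]1CI | intermediate
10 | iodomagnesium (R)-[(3S,4S,5S)-3-acetyl-4-(iodomethyl)-5-Ar-oxolan-3-yl](Ar)methanolate (carbinol carbon cis to CH2I; formed in the flask, not isolated) | CC(=O)[C@@]1(CO[C@H](c2ccc(O[Si](C(C)C)(C(C)C)C(C)C)c(OC)c2)[C@H]1CI)[C@H](O[Mg]I)c1ccc(O[Si](C(C)C)(C(C)C)C(C)C)c(OC)c1 | intermediate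
11 | 1-[(1S,2R,5R,6S)-2,6-bis(Ar)-3,7-dioxabicyclo[3.3.0]octan-1-yl]ethan-1-one (cis-fused, both aryl groups exo) | COc1cc([C@H]2OC[C@]3(C(C)=O)[C@@H](c4ccc(O[Si](C(C)C)(C(C)C)C(C)C)c(OC)c4)OC[C@H]23)ccc1O[Si](C(C)C)(C(C)C)C(C)C | intermediate
12 | (1S,2R,5R,6S)-2,6-bis(Ar)-3,7-dioxabicyclo[3.3.0]octan-1-yl acetate | COc1cc([C@H]2OC[C@]3(OC(C)=O)[C@@H](c4ccc(O[Si](C(C)C)(C(C)C)C(C)C)c(OC)c4)OC[C@H]23)ccc1O[Si](C(C)C)(C(C)C)C(C)C | intermediate
13 | 1-acetoxypinoresinol, (1S,2R,5R,6S)-2,6-bis(4-hydroxy-3-methoxyphenyl)-3,7-dioxabicyclo[3.3.0]octan-1-yl acetate | COc1cc([C@H]2OC[C@]3(OC(C)=O)[C@@H](c4ccc(O)c(OC)c4)OC[C@H]23)ccc1O | target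

**Step count and risks**

Total step count: 8. Longest linear sequence: 8 steps (1 → 2 → 3 → 4 → 6 → 8 → 11 → 12 → 13); aldehyde 2 is used a second time in step 6.

Steps most likely to fail:

1. Step 6 (proposed new method). What may go wrong: diversion of the iodo enolate by intramolecular O-alkylation or by re-closure to the cyclopropane; enolate equilibration to the methyl side followed by aldol condensation; and incomplete reversal of the aldol step, so that material stays as an aldolate that cannot close.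

2. Step 5. What may go wrong: 1,2-hydride shift of the gold carbene from the neighbouring ether CH2, a second oxidation of the carbene by the N-oxide, enyne cycloisomerisation before oxidation, or poor facial selectivity in the cyclopropanation. Fallback, setting out from 4 and returning at 8:
   - 4 is O-alkylated with ethyl 2-(bromomethyl)acrylate (NaH, THF, 0 °C) to ethyl 2-({[(1S)-1-Ar-prop-2-en-1-yl]oxy}methyl)prop-2-enoate F1.
   - Ring-closing metathesis (second-generation Grubbs catalyst, CH2Cl2, 40 °C) should give ethyl (5S)-5-Ar-2,5-dihydrofuran-3-carboxylate F2.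
   - Corey–Chaykovsky cyclopropanation (Me3S(O)I, NaH, DMSO, rt), with the ylide adding anti to the neighbouring aryl group, should give ethyl (1S,4S,5S)-4-Ar-3-oxabicyclo[3.1.0]hexane-1-carboxylate F3.
   - MeNH(OMe)·HCl and i-PrMgCl (THF, −20 °C) convert the ester into (1S,4S,5S)-N-methoxy-N-methyl-4-Ar-3-oxabicyclo[3.1.0]hexane-1-carboxamide F4.
   - MeMgBr (THF, 0 °C) gives 8.

3. Step 7. What may go wrong: slow oxygen insertion at the hindered, β-oxygenated ketone, with competing oxidation of the electron-rich arenes by the peracid. Fallback, setting out from 11 and returning at 12, which degrades the acetyl group and re-installs oxygen by radical decarboxylation: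
   - Enolisation, possible only toward the methyl group (LiN(SiMe3)2, Me3SiCl, THF, −78 °C), gives the silyl enol ether, (1S,2R,5R,6S)-2,6-bis(Ar)-1-[1-(trimethylsilyloxy)ethenyl]-3,7-dioxabicyclo[3.3.0]octane F5.
   - Ozonolysis (O3, CH2Cl2, −78 °C; Me2S; aqueous work-up) gives (1S,2R,5R,6S)-2,6-bis(Ar)-3,7-dioxabicyclo[3.3.0]octane-1-carboxylic acid F6.
   - Coupling with N-hydroxypyridine-2-thione (DCC, DMAP, CH2Cl2, dark) gives the thiohydroxamate ester, 2-thioxopyridin-1(2H)-yl (1S,2R,5R,6S)-2,6-bis(Ar)-3,7-dioxabicyclo[3.3.0]octane-1-carboxylate F7.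
   - Barton decarboxylation under oxygen (hν, O2, t-BuSH, toluene) gives the ring-fusion hydroperoxide, (1S,2R,5R,6S)-1-hydroperoxy-2,6-bis(Ar)-3,7-dioxabicyclo[3.3.0]octane F8. The cis ring fusion forces oxygen to enter on the convex face, so configuration is retained.
   - Reduction with P(OMe)3 gives the tertiary alcohol, (1S,2R,5R,6S)-2,6-bis(Ar)-3,7-dioxabicyclo[3.3.0]octan-1-ol F9.
   - Acetylation (Ac2O, DMAP, Et3N, CH2Cl2, 40 °C) gives 12.

**Further compounds**

F1 | step 5 | ethyl 2-({[(1S)-1-Ar-prop-2-en-1-yl]oxy}methyl)prop-2-enoate | C=C[C@H](OCC(=C)C(=O)OCC)c1ccc(O[Si](C(C)C)(C(C)C)C(C)C)c(OC)c1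
F2 | step 5 | ethyl (5S)-5-Ar-2,5-dihydrofuran-3-carboxylate | CCOC(=O)C1=C[C@@H](c2ccc(O[Si](C(C)C)(C(C)C)C(C)C)c(OC)c2)OC1
F3 | step 5 | ethyl (1S,4S,5S)-4-Ar-3-oxabicyclo[3.1.0]hexane-1-carboxylate | CCOC(=O)[C@]12CO[C@H](c3ccc(O[Si](C(C)C)(C(C)C)C(C)C)c(OC)c3)[C@H]1C2
F4 | step 5 | (1S,4S,5S)-N-methoxy-N-methyl-4-Ar-3-oxabicyclo[3.1.0]hexane-1-carboxamide | CON(C)C(=O)[C@]12CO[C@H](c3ccc(O[Si](C(C)C)(C(C)C)C(C)C)c(OC)c3)[C@H]1C2
F5 | step 7 | (1S,2R,5R,6S)-2,6-bis(Ar)-1-[1-(trimethylsilyloxy)ethenyl]-3,7-dioxabicyclo[3.3.0]octane | COc1cc([C@H]2OC[C@]3(C(=C)O[Si](C)(C)C)[C@@H](c4ccc(O[Si](C(C)C)(C(C)C)C(C)C)c(OC)c4)OC[C@H]23)ccc1O[Si](C(C)C)(C(C)C)C(C)C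
F6 | step 7 | (1S,2R,5R,6S)-2,6-bis(Ar)-3,7-dioxabicyclo[3.3.0]octane-1-carboxylic acid | COc1cc([C@H]2OC[C@]3(C(=O)O)[C@@H](c4ccc(O[Si](C(C)C)(C(C)C)C(C)C)c(OC)c4)OC[C@H]23)ccc1O[Si](C(C)C)(C(C)C)C(C)C
F7 | step 7 | 2-thioxopyridin-1(2H)-yl (1S,2R,5R,6S)-2,6-bis(Ar)-3,7-dioxabicyclo[3.3.0]octane-1-carboxylate | COc1cc([C@H]2OC[C@]3(C(=O)On5ccccc5=S)[C@@H](c4ccc(O[Si](C(C)C)(C(C)C)C(C)C)c(OC)c4)OC[C@H]23)ccc1O[Si](C(C)C)(C(C)C)C(C)C
F8 | step 7 | (1S,2R,5R,6S)-1-hydroperoxy-2,6-bis(Ar)-3,7-dioxabicyclo[3.3.0]octane | COc1cc([C@H]2OC[C@]3(OO)[C@@H](c4ccc(O[Si](C(C)C)(C(C)C)C(C)C)c(OC)c4)OC[C@H]23)ccc1O[Si](C(C)C)(C(C)C)C(C)C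
F9 | step 7 | (1S,2R,5R,6S)-2,6-bis(Ar)-3,7-dioxabicyclo[3.3.0]octan-1-ol | COc1cc([C@H]2OC[C@]3(O)[C@@H](c4ccc(O[Si](C(C)C)(C(C)C)C(C)C)c(OC)c4)OC[C@H]23)ccc1O[Si](C(C)C)(C(C)C)C(C)C
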